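## Analysis of the target

Selaginellin U (16) is an achiral polyphenol, C34H24O4, built on one benzene ring, ring A. Its four adjacent positions carry four different carbon substituents: a methyl group on C1, a (4-hydroxyphenyl)ethynyl group (C8≡C9) on C2, the quinone methide carbon C7 on C3 and a 4-hydroxyphenyl ring on C4, with hydrogen on C5 and C6. C7 is the centre of a fuchsone-type p-quinone methide, double-bonded to a cyclohexa-2,5-dienone ring and single-bonded to ring A and to a second 4-hydroxyphenyl ring. The dienone ring is symmetric about the C7 double bond and exchanges roles with the phenol ring by proton shift, so no alkene geometry has to be set; the molecule has no stereocentre, and the two that appear along the route (in 5 and in 12) are racemic and temporary. The sensitive groups are the quinone methide (electrophilic at C7, open to water, nucleophiles and reductants), three free phenols, and a diarylalkyne ortho to a carbon that can carry positive charge. The difficulty is the 1,2,3,4-pattern of ring A: C7 is flanked on both sides and must take two aryl groups, and the neighbouring one-carbon branches C7 and C8 must reach different oxidation levels (carboxyl level for twofold arylation, aldehyde level for the alkyne). The strategy rests on this pair: joined as the lactone C7(=O)–O–C8, ring A is a phthalide, in which C3–C4 with C7 and the aryl group is the arylpropiolic acid 3 and C2–C1–C6–C5 with C8 and the methyl group is the dienol 2, whose ester 4 can cyclise in one orientation only.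

## Retrosynthetic reasoning

**16 back to 15.** The last operation unmasks everything fragile at once. In the forward sense, four O–CH3 bonds and the C7–OH bond of the tetramethyl ether carbinol 15 are broken by one Lewis acid treatment. The resulting C7 cation loses a phenolic proton to give the quinone methide of 16. This keeps the phenols and the electrophilic C7 away from every organometallic and oxidising reagent of the route.

**15 back to 13 and 14.** The C9–aryl bond is cut, not C2–C8. The terminal alkyne C–H of 13 lies outside the crowded zone around ring A, so a Sonogashira coupling with aryl iodide 14 should be routine. A cut at C2–C8 would call for a coupling at a position with both ortho sites occupied, and for a halide on C2 that the ring construction does not supply.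

**13 back to 12.** C9 is taken off, which returns C8 to the aldehyde level. With the C7 hydroxyl next to it, hydroxy aldehyde 11 exists as lactol 12. The forward step is a one-carbon homologation under mild base that draws on the small share of open form 11.

**12 back to 10.** This is an adjustment of oxidation level only: C8 goes back to a primary benzylic alcohol. In diol 10 the other hydroxyl is tertiary and cannot be oxidised, so the forward step needs no protecting group. It does need an oxidant that stops at the lactol.

**10 back to 6 and 8 (from 7).** Both C7–aryl bonds are cut together. The two aryl groups on C7 are identical until the last step, so a carboxyl-level C7 can take them in one operation, by way of keto alkoxide 9. In phthalide 6, C7 is the lactone carbonyl and C8 is already the reduced carbon. The difference in oxidation level between the two branches is therefore built into the ring and needs no selective reaction.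

**6 back to 5.** Two hydrogens are added back to ring A. The cyclohexa-1,4-diene 5, with its C3=C4 alkene conjugated to the lactone carbonyl, is the retron of an alkyne plus diene cycloaddition. The forward step is a dehydrogenation driven by aromaticity.

**5 back to 4.** The key disconnection cuts C2–C3 and C4–C5. The lactone becomes a three-atom tether between the diene terminus C2 and the alkyne carbon C3 in the acyclic ester 4. The gain is both rings and the full substitution pattern of ring A from an open-chain ester. The tether leaves only one orientation; an untethered union would leave it to the opposing directing effects of the C2 substituent and the C1 methyl group. The forward reaction must bring the s-cis diene and the ynoate together through the less favoured ester rotamer, so it needs heat.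

**4 back to 2 and 3.** The ester C7–O bond is cut to give dienol 2 and the purchasable acid 3. The forward step is a mild esterification that leaves the diene and its E geometry alone.

**2 back to 1.** The vinyl group of 2 comes from the terminal alkyne of enynol 1 by semihydrogenation. Compound 1 is purchasable with the E trisubstituted alkene in place.

## Alternatives that were turned down

**Alternative 1:** Ring A is opened across C1–C6 and C3–C4 into two three-carbon pieces.
- **Disconnection:** the dinucleophile is 1-methoxy-1,3-bis(trimethylsilyloxy)penta-1,3-diene A1, which carries C7 as the ester carbon, C3, an oxygenated C2 and C1 with its methyl group. The dielectrophile is (E)-1-(4-methoxyphenyl)-3-(trimethylsilyloxy)prop-2-en-1-one A2, which carries C4 with its aryl group, C5 and C6.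
- **Forward key step:** a TiCl4-mediated formal (3+3) cyclocondensation. The terminal carbon of A1 adds to the silyloxy-bearing carbon of A2, the central carbon closes onto the aryl ketone, and loss of silanol gives the salicylate A3, methyl 2-hydroxy-6-(4-methoxyphenyl)-3-methylbenzoate. The phenol is then activated as triflate A4, coupled at C2 with an arylacetylene, the ester is arylated twice and the ethers are cleaved.
- **For:** the ring is aromatic as formed, C7 is already an ester, and the C2 phenol is a ready handle. No redox work at C8 is needed, and only four steps follow the ring closure, against six in the chosen route. On step economy after ring formation and on convergence this alternative is the stronger.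
- **Against:** the orientation depends on the diene terminus choosing the masked aldehyde carbon of A2 over its aryl ketone carbon; the opposite choice gives the 4-aryl isomer. Both components are moisture-sensitive silyl enol ethers that each need two operations to prepare. The C2–C8 bond must then be made by coupling at triflate A4, which has an ester and a methyl group in its two ortho positions.
- **Comparison:** the chosen strategy gives an orientation fixed by connectivity and not by relative electrophilicity. It carries the C2–C8 bond in from the dienol, so that bond never has to be made at a hindered ring position. Its ring-forming step needs no reagent.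

**Alternative 2:** The tolane is cut so that C9 counts as an inserted carbon.
- **Disconnection:** C8 returns to a diaryl ketone in 2-(4-methoxybenzoyl)-6-(4-methoxyphenyl)-3-methylbenzoic acid A5.
- **Forward key step:** lithiated trimethylsilyldiazomethane A6 adds to the C8 ketone of A5. Peterson elimination and loss of N2 give an alkylidene carbene, and a 1,2-aryl shift (Fritsch–Buttenberg–Wiechell type) gives the alkynyl acid A7, 2-[(4-methoxyphenyl)ethynyl]-6-(4-methoxyphenyl)-3-methylbenzoic acid. Esterification, twofold arylation of C7 and ether cleavage follow.
- **For:** the alkyne forms without a transition metal and without an aldehyde stage. Either aryl group may migrate, since both shifts give the same tolane. C7 is at the carboxyl level directly afterwards. On the elegance of the alkyne construction and on the number of steps after the key step this alternative is the stronger.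
- **Against:** it leaves the main problem open. A5 needs the ketone on the C2 branch and the acid on the C3 branch of a phthalic acid derivative, and nothing in the structure biases that choice. A 2-aroylbenzoic acid also exists largely as its cyclic hydroxy lactone tautomer, which masks the ketone. The carboxylate consumes base and can trap the carbene. The ketone of A5 is flanked on both sides, against the bulky silyl carbanion A6.
- **Comparison:** the chosen strategy settles the regiochemistry of ring A and the distinction between C7 and C8 in one step, and then makes the alkyne by two routine reactions.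

**Alternative 3:** Ring A is cut at C2–C3, C1–C6 and C4–C5 into three alkynes.
- **Disconnection:** two alkynes are tied by an ester of reversed orientation, C8(=O)–O–C7H(aryl), in racemic 1,3-bis(4-methoxyphenyl)prop-2-yn-1-yl but-2-ynoate A8. Acetylene A9 supplies C5 and C6.
- **Forward key step:** a RhCl(PPh3)3-catalysed (2+2+2) cyclotrimerisation. Oxidative coupling of the two alkynes of A8 forms C2–C3 in a rhodacyclopentadiene, A9 inserts, and reductive elimination gives racemic 3,4-bis(4-methoxyphenyl)-7-methylphthalide A10. C8 then needs partial reduction and homologation, C7 needs oxidation to the ketone level and a second aryl group, and coupling and ether cleavage finish.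
- **For:** ring A is aromatic as formed and the step is catalytic and mild. The C4 aryl group and one C7 aryl group are in place from the start. The tether fixes the orientation, as in the chosen route. C8 reaches the aldehyde level by simple partial reduction of a lactone, with no risk of over-oxidation; on that point this alternative is the stronger.
- **Against:** A8 is an ester of an alcohol that is both propargylic and 4-methoxybenzylic. It should ionise easily, by rearrangement, substitution or metal insertion into the C–O bond. Gaseous A9 has to compete with self-coupling of the diyne and with its own oligomerisation. Six steps still follow A10, because only one aryl group is on C7 and C7 is at the wrong oxidation level.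
- **Comparison:** the chosen strategy uses a stable primary allylic ester, needs neither gas nor metal in the ring-forming step, and delivers the lactone with C7 as the carbonyl, so both C7 aryl groups enter in one operation.

Key step: step 3

Remark: enynol 1 is taken as the single E isomer; any Z isomer would give a dienyl ester that is not expected to cyclise in step 3.

## Route

**Step 1**
Reactants: 1 (E)-3-methylpent-2-en-4-yn-1-ol
Product: 2 (E)-3-methylpenta-2,4-dien-1-ol
Conditions: H2 (1 atm, stopped at 1 equiv), Lindlar catalyst (Pd/CaCO3 poisoned with Pb(OAc)2), quinoline, Et2O, 0 °C to rt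
Reagents that add atoms: none
Why: Lindlar semihydrogenation; the poisoned palladium surface, moderated further by quinoline, should reduce the terminal alkyne to the vinyl group much faster than it touches the diene formed. The trisubstituted E alkene is not involved, so its geometry passes into 2, which is volatile and is best carried on as a concentrated solution.

**Step 2**
Reactants: 2 (E)-3-methylpenta-2,4-dien-1-ol; 3 3-(4-methoxyphenyl)prop-2-ynoic acid
Product: 4 (E)-3-methylpenta-2,4-dien-1-yl 3-(4-methoxyphenyl)prop-2-ynoate
Conditions: DCC (1.1 equiv), DMAP (0.1 equiv), CH2Cl2, −20 to 0 °C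
Reagents that add atoms: none
Why: Steglich esterification through the O-acylisourea and the acylpyridinium ion; a primary allylic alcohol is acylated on oxygen without allylic transposition. Adding DCC last and cold to acid, alcohol and DMAP should keep the activated arylpropiolic acid from condensing with itself.

**Step 3**
Reactants: 4 (E)-3-methylpenta-2,4-dien-1-yl 3-(4-methoxyphenyl)prop-2-ynoate
Product: 5 rac-7-(4-methoxyphenyl)-4-methyl-3a,6-dihydroisobenzofuran-1(3H)-one
Conditions: 1,2-dichlorobenzene (0.01 M), BHT (0.1 equiv), Ar, 180 °C
Reagents that add atoms: none
Why: Thermal intramolecular Diels–Alder reaction of type 1 (tether on the diene terminus), the closest known case being the cyclisation of penta-2,4-dienyl propiolates to dihydrophthalides: a concerted, suprafacial (4+2) addition of the ynoate C3≡C4 to the s-cis diene C2=C1–C6=C5 forms C2–C3 and C4–C5 in one transition state. The six-membered carbocycle closes through these two bonds as a cyclohexa-1,4-diene, and the γ-lactone closes through C2–C3 alone, in a 5-exo sense with respect to both the alkyne and the C2=C1 alkene. Regiochemistry is the only selectivity needed and the substrate secures it: the bridge C8–O–C7 is too short to let C3 reach C5, so C3 (bearing C7) can bond only to C2 (bearing C8) and the anisyl-bearing C4 only to the free terminus C5. The E geometry of the C2=C1 alkene places C8 on the outside of the s-cis diene, so the tether can fold under the diene without a clash at C5 and no 1,5-hydrogen shift is open. Heat is needed because the ester must leave its preferred Z rotamer for the E rotamer found in the lactone; heat is chosen over a Lewis acid because a Lewis acid bound to the ester would ionise the pentadienylic C8–O bond. High dilution, exclusion of air and a radical inhibitor should hold back diene polymerisation. The one new stereocentre, C3a of 5 (ring carbon C2), forms without control as a racemate, which does not matter because step 4 removes it; isomerisation or partial air oxidation of the 1,4-diene would be equally harmless.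

**Step 4**
Reactants: 5 rac-7-(4-methoxyphenyl)-4-methyl-3a,6-dihydroisobenzofuran-1(3H)-one
Product: 6 7-(4-methoxyphenyl)-4-methylisobenzofuran-1(3H)-one
Conditions: DDQ (1.2 equiv), toluene, rt to 60 °C
Reagents that add atoms: none
Why: Dehydrogenation by a high-potential quinone: hydride abstraction from a doubly allylic position of the cyclohexa-1,4-diene and loss of a proton give the arene, with aromatisation as driving force, and the stereocentre of 5 disappears. The anisyl ether, the lactone and the ring methyl group should not be attacked under these mild conditions.

**Step 5**
Reactants: 6 7-(4-methoxyphenyl)-4-methylisobenzofuran-1(3H)-one; 7 4-bromoanisole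
Product: 10 [2-(hydroxymethyl)-6-(4-methoxyphenyl)-3-methylphenyl]bis(4-methoxyphenyl)methanol, via 4-methoxyphenyllithium 8 (not isolated), via keto alkoxide 9 (not isolated)
Conditions: 7 (3.5 equiv), n-BuLi (3.3 equiv), THF, −78 °C; then 6, −78 °C to rt; H2O
Reagents that add atoms: none
Why: Bromine–lithium exchange gives aryllithium 8, which adds twice to the lactone carbonyl C7: the first adduct, a lithium hemiketal, opens to keto alkoxide 9, and the diaryl ketone takes up the second equivalent to give the triaryl carbinol. Twofold 1,2-addition of aryllithiums to phthalides and hindered benzoates is standard; the neutral aqueous quench avoids acid-promoted closure of the diol to a cyclic ether.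

**Step 6**
Reactants: 10 [2-(hydroxymethyl)-6-(4-methoxyphenyl)-3-methylphenyl]bis(4-methoxyphenyl)methanol
Product: 12 rac-3,3,4-tris(4-methoxyphenyl)-7-methyl-1,3-dihydroisobenzofuran-1-ol, via hydroxy aldehyde 11 (not isolated)
Conditions: IBX (1.3 equiv), DMSO/THF (1:1), rt
Reagents that add atoms: none
Why: Oxidation with the pentavalent iodine reagent IBX, a known way to take 1,4-diols to γ-lactols and stop there; only the primary benzylic alcohol can be oxidised, and hydroxy aldehyde 11 should close at once (5-exo-trig, helped by the geminal aryl groups) onto the tertiary alcohol. IBX is preferred to MnO2 because MnO2 can carry a benzylic lactol on to the lactone. The lactol carbon is a stereocentre that forms as a racemate and is lost in step 7.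

**Step 7**
Reactants: 12 rac-3,3,4-tris(4-methoxyphenyl)-7-methyl-1,3-dihydroisobenzofuran-1-ol
Product: 13 [2-ethynyl-6-(4-methoxyphenyl)-3-methylphenyl]bis(4-methoxyphenyl)methanol
Conditions: dimethyl (1-diazo-2-oxopropyl)phosphonate (2.5 equiv), K2CO3 (4 equiv), MeOH/THF (2:1), rt to 40 °C
Reagents that add atoms: dimethyl (1-diazo-2-oxopropyl)phosphonate (Ohira–Bestmann reagent), CC(=O)C(=[N+]=[N-])P(=O)(OC)OC
Why: Ohira–Bestmann variant of the Seyferth–Gilbert homologation: methoxide removes the acetyl group of the reagent, the diazomethylphosphonate anion adds to the ring-opened tautomer of lactol 12 (the open form 11 met in step 6, present in small share at equilibrium), and Horner–Wadsworth–Emmons-type elimination, loss of N2 and 1,2-hydrogen shift give the terminal alkyne, C9 coming from the reagent. Lactols are established substrates, and carbonate in methanol should be too weak a base to cyclise the tertiary alcohol onto the new alkyne.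

**Step 8**
Reactants: 13 [2-ethynyl-6-(4-methoxyphenyl)-3-methylphenyl]bis(4-methoxyphenyl)methanol; 14 4-iodoanisole
Product: 15 {6-(4-methoxyphenyl)-2-[(4-methoxyphenyl)ethynyl]-3-methylphenyl}bis(4-methoxyphenyl)methanol
Conditions: PdCl2(PPh3)2 (3 mol %), CuI (6 mol %), Et3N/THF (1:1), degassed, 45 °C
Reagents that add atoms: none
Why: Sonogashira coupling: oxidative addition of aryl iodide 14 to zerovalent palladium, transmetalation from the copper acetylide of 13 and reductive elimination form the C9–aryl bond. The reacting alkyne C–H lies outside the crowded region of ring A and the hindered tertiary alcohol is a poor nucleophile towards the alkyne; degassing suppresses Glaser homocoupling.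

**Step 9**
Reactants: 15 {6-(4-methoxyphenyl)-2-[(4-methoxyphenyl)ethynyl]-3-methylphenyl}bis(4-methoxyphenyl)methanol
Product: 16 selaginellin U, 4-[(4-hydroxyphenyl){4'-hydroxy-3-[(4-hydroxyphenyl)ethynyl]-4-methyl-[1,1'-biphenyl]-2-yl}methylidene]cyclohexa-2,5-dien-1-one
Conditions: BBr3 (8 equiv), CH2Cl2, −78 to 0 °C; then ice-water
Reagents that add atoms: none
Why: Lewis acid cleavage of the four aryl methyl ethers by BBr3, which also ionises the tertiary alcohol to the triarylmethyl cation at C7. On hydrolysis this 4-hydroxyphenyl-substituted cation loses a phenolic proton and gives the p-quinone methide, so the net change is four demethylations and one dehydration; no stereochemical element is created.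

## Compound list

1 | (E)-3-methylpent-2-en-4-yn-1-ol | C#C/C(C)=C/CO | starting material
2 | (E)-3-methylpenta-2,4-dien-1-ol | C=C/C(C)=C/CO | intermediate
3 | 3-(4-methoxyphenyl)prop-2-ynoic acid | COc1ccc(cc1)C#CC(=O)O | starting material
4 | (E)-3-methylpenta-2,4-dien-1-yl 3-(4-methoxyphenyl)prop-2-ynoate | C=C/C(C)=C/COC(=O)C#Cc1ccc(OC)cc1 | intermediate
5 | rac-7-(4-methoxyphenyl)-4-methyl-3a,6-dihydroisobenzofuran-1(3H)-one | CC1=CCC(c2ccc(OC)cc2)=C2C(=O)OCC12 | intermediate
6 | 7-(4-methoxyphenyl)-4-methylisobenzofuran-1(3H)-one | Cc1ccc(-c2ccc(OC)cc2)c2C(=O)OCc12 | intermediate
7 | 4-bromoanisole | COc1ccc(Br)cc1 | starting material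
8 | 4-methoxyphenyllithium | [Li]c1ccc(OC)cc1 | intermediate (not isolated)
9 | lithium [2-(4-methoxybenzoyl)-3-(4-methoxyphenyl)-6-methylphenyl]methanolate | [Li+].[O-]Cc1c(C)ccc(-c2ccc(OC)cc2)c1C(=O)c1ccc(OC)cc1 | intermediate (not isolated)
10 | [2-(hydroxymethyl)-6-(4-methoxyphenyl)-3-methylphenyl]bis(4-methoxyphenyl)methanol | Cc1ccc(-c2ccc(OC)cc2)c(C(O)(c2ccc(OC)cc2)c2ccc(OC)cc2)c1CO | intermediate
11 | 2-[hydroxybis(4-methoxyphenyl)methyl]-3-(4-methoxyphenyl)-6-methylbenzaldehyde | Cc1ccc(-c2ccc(OC)cc2)c(C(O)(c2ccc(OC)cc2)c2ccc(OC)cc2)c1C=O | intermediate (not isolated)
12 | rac-3,3,4-tris(4-methoxyphenyl)-7-methyl-1,3-dihydroisobenzofuran-1-ol | Cc1ccc(-c2ccc(OC)cc2)c2c1C(O)OC2(c1ccc(OC)cc1)c1ccc(OC)cc1 | intermediate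
13 | [2-ethynyl-6-(4-methoxyphenyl)-3-methylphenyl]bis(4-methoxyphenyl)methanol | Cc1ccc(-c2ccc(OC)cc2)c(C(O)(c2ccc(OC)cc2)c2ccc(OC)cc2)c1C#C | intermediate
14 | 4-iodoanisole | COc1ccc(I)cc1 | starting material
15 | {6-(4-methoxyphenyl)-2-[(4-methoxyphenyl)ethynyl]-3-methylphenyl}bis(4-methoxyphenyl)methanol | Cc1ccc(-c2ccc(OC)cc2)c(C(O)(c2ccc(OC)cc2)c2ccc(OC)cc2)c1C#Cc1ccc(OC)cc1 | intermediate
16 | selaginellin U | Cc1ccc(-c2ccc(O)cc2)c(C(=C2C=CC(=O)C=C2)c2ccc(O)cc2)c1C#Cc1ccc(O)cc1 | target

## Step count and least certain steps

Total step count: 9. Longest linear sequence: 9 steps (1 to 16); 3, 7 and 14 enter as purchased materials.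

**Step 3 (key step).** The cycloaddition may be too slow to compete with thermal loss of the diene. The reactive ester rotamer is thinly populated, and the donor aryl group both damps the ynoate and crowds the forming C4–C5 bond. Polymerisation and a 3,3-acyloxy shift with E/Z scrambling could then take over.
Fallback: take the aryl group out of the cycloaddition and bring it in afterwards by cross-coupling. The fallback sets out from dienol 2. Esterification of 2 with 3-(trimethylsilyl)propiolic acid (DCC, DMAP) should give (E)-3-methylpenta-2,4-dien-1-yl 3-(trimethylsilyl)prop-2-ynoate F1, whose ynoate carries no donor group and tolerates harder heating. Thermal intramolecular Diels–Alder reaction would give rac-4-methyl-7-(trimethylsilyl)-3a,6-dihydroisobenzofuran-1(3H)-one F2, DDQ would give 4-methyl-7-(trimethylsilyl)isobenzofuran-1(3H)-one F3, and ipso-iododesilylation with ICl would give 7-iodo-4-methylisobenzofuran-1(3H)-one F4. Suzuki coupling of F4 with 4-methoxyphenylboronic acid (Pd(PPh3)4, K2CO3, dioxane/H2O) comes back to the route at phthalide 6.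

**Step 5.** The addition may stop after one aryl group. The lithium hemiketal of a carbonyl flanked by an ortho aryl group may fail to open, or the aryllithium may act as a base at the benzylic lactone CH2.
Fallback: add the two aryl groups in separate stages. The fallback sets out from 6. One equivalent of 8 at −78 °C with a cold quench should give [2-(hydroxymethyl)-6-(4-methoxyphenyl)-3-methylphenyl](4-methoxyphenyl)methanone F5. TBSCl and imidazole would cap the primary alcohol and fix the open ketone as [2-({[tert-butyl(dimethyl)silyl]oxy}methyl)-6-(4-methoxyphenyl)-3-methylphenyl](4-methoxyphenyl)methanone F6. A further portion of 8, with anhydrous CeCl3 as an additive that lowers the basicity of the reagent, would add to the ketone to give [2-({[tert-butyl(dimethyl)silyl]oxy}methyl)-6-(4-methoxyphenyl)-3-methylphenyl]bis(4-methoxyphenyl)methanol F7, and TBAF comes back to the route at diol 10.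

**Step 6.** Two things can go wrong: over-oxidation of the benzylic lactol, or acid-induced ionisation of the bis-anisyl carbinol followed by ring closure onto the CH2OH group.
Fallback: give up stopping at the lactol. The fallback sets out from 10. Excess activated MnO2 in CH2Cl2 (neutral, heterogeneous) should drive the diol through to the lactone 3,3,4-tris(4-methoxyphenyl)-7-methylisobenzofuran-1(3H)-one F8. Partial reduction with DIBAL-H (toluene, −78 °C) comes back at lactol 12.

**Step 7.** The homologation may stall because the aldehyde is both masked as a gem-diaryl lactol and flanked on both sides. Long exposure to base then invites cyclisation of the carbinol oxygen onto the alkyne.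
Fallback: change the order so that the aldehyde is free and the aryl groups add last. The fallback sets out from phthalide 6. Saponification (KOH, MeOH/H2O) should give potassium 2-(hydroxymethyl)-6-(4-methoxyphenyl)-3-methylbenzoate F9, and alkylation of the dried salt with MeI in DMF would give methyl 2-(hydroxymethyl)-6-(4-methoxyphenyl)-3-methylbenzoate F10, which is used at once before it can close back to the lactone. Dess–Martin oxidation would give methyl 2-formyl-6-(4-methoxyphenyl)-3-methylbenzoate F11, the Ohira–Bestmann reaction would give methyl 2-ethynyl-6-(4-methoxyphenyl)-3-methylbenzoate F12, and Sonogashira coupling with 14 would give methyl 6-(4-methoxyphenyl)-2-[(4-methoxyphenyl)ethynyl]-3-methylbenzoate F13. Twofold addition of 8 to the ester group of F13 comes back to the route at 15.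

**Step 9.** The long-lived C7 cation may react further: Friedel–Crafts closure onto the neighbouring anisyl ring on C4, addition of HBr to the alkyne, or incomplete ether cleavage.
Fallback: separate deprotection from dehydration and avoid the Lewis acid. The fallback sets out from 15. Nucleophilic demethylation with NaSEt in DMF at 130 °C should give {6-(4-hydroxyphenyl)-2-[(4-hydroxyphenyl)ethynyl]-3-methylphenyl}bis(4-hydroxyphenyl)methanol F14; its phenolate-rich alkyne resists thiolate addition. Brief exposure to dilute acetic acid would dehydrate the carbinol and come back at target 16.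

## Further compounds

F1 | step 3 | (E)-3-methylpenta-2,4-dien-1-yl 3-(trimethylsilyl)prop-2-ynoate | C=C/C(C)=C/COC(=O)C#C[Si](C)(C)C
F2 | step 3 | rac-4-methyl-7-(trimethylsilyl)-3a,6-dihydroisobenzofuran-1(3H)-one | CC1=CCC([Si](C)(C)C)=C2C(=O)OCC12
F3 | step 3 | 4-methyl-7-(trimethylsilyl)isobenzofuran-1(3H)-one | Cc1ccc([Si](C)(C)C)c2C(=O)OCc12
F4 | step 3 | 7-iodo-4-methylisobenzofuran-1(3H)-one | Cc1ccc(I)c2C(=O)OCc12
F5 | step 5 | [2-(hydroxymethyl)-6-(4-methoxyphenyl)-3-methylphenyl](4-methoxyphenyl)methanone | OCc1c(C)ccc(-c2ccc(OC)cc2)c1C(=O)c1ccc(OC)cc1
F6 | step 5 | [2-({[tert-butyl(dimethyl)silyl]oxy}methyl)-6-(4-methoxyphenyl)-3-methylphenyl](4-methoxyphenyl)methanone | CC(C)(C)[Si](C)(C)OCc1c(C)ccc(-c2ccc(OC)cc2)c1C(=O)c1ccc(OC)cc1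
F7 | step 5 | [2-({[tert-butyl(dimethyl)silyl]oxy}methyl)-6-(4-methoxyphenyl)-3-methylphenyl]bis(4-methoxyphenyl)methanol | CC(C)(C)[Si](C)(C)OCc1c(C)ccc(-c2ccc(OC)cc2)c1C(O)(c1ccc(OC)cc1)c1ccc(OC)cc1
F8 | step 6 | 3,3,4-tris(4-methoxyphenyl)-7-methylisobenzofuran-1(3H)-one | Cc1ccc(-c2ccc(OC)cc2)c2c1C(=O)OC2(c1ccc(OC)cc1)c1ccc(OC)cc1
F9 | step 7 | potassium 2-(hydroxymethyl)-6-(4-methoxyphenyl)-3-methylbenzoate | [K+].[O-]C(=O)c1c(CO)c(C)ccc1-c1ccc(OC)cc1
F10 | step 7 | methyl 2-(hydroxymethyl)-6-(4-methoxyphenyl)-3-methylbenzoate | COC(=O)c1c(CO)c(C)ccc1-c1ccc(OC)cc1
F11 | step 7 | methyl 2-formyl-6-(4-methoxyphenyl)-3-methylbenzoate | COC(=O)c1c(C=O)c(C)ccc1-c1ccc(OC)cc1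
F12 | step 7 | methyl 2-ethynyl-6-(4-methoxyphenyl)-3-methylbenzoate | COC(=O)c1c(C#C)c(C)ccc1-c1ccc(OC)cc1
F13 | step 7 | methyl 6-(4-methoxyphenyl)-2-[(4-methoxyphenyl)ethynyl]-3-methylbenzoate | COC(=O)c1c(C#Cc2ccc(OC)cc2)c(C)ccc1-c1ccc(OC)cc1
F14 | step 9 | {6-(4-hydroxyphenyl)-2-[(4-hydroxyphenyl)ethynyl]-3-methylphenyl}bis(4-hydroxyphenyl)methanol | Cc1ccc(-c2ccc(O)cc2)c(C(O)(c2ccc(O)cc2)c2ccc(O)cc2)c1C#Cc1ccc(O)cc1
A1 | alternative 1 | 1-methoxy-1,3-bis(trimethylsilyloxy)penta-1,3-diene (enol ether geometry not defined) | COC(O[Si](C)(C)C)=CC(O[Si](C)(C)C)=CC
A2 | alternative 1 | (E)-1-(4-methoxyphenyl)-3-(trimethylsilyloxy)prop-2-en-1-one | COc1ccc(cc1)C(=O)/C=C/O[Si](C)(C)C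
A3 | alternative 1 | methyl 2-hydroxy-6-(4-methoxyphenyl)-3-methylbenzoate | COC(=O)c1c(O)c(C)ccc1-c1ccc(OC)cc1
A4 | alternative 1 | methyl 6-(4-methoxyphenyl)-3-methyl-2-{[(trifluoromethyl)sulfonyl]oxy}benzoate | COC(=O)c1c(OS(=O)(=O)C(F)(F)F)c(C)ccc1-c1ccc(OC)cc1
A5 | alternative 2 | 2-(4-methoxybenzoyl)-6-(4-methoxyphenyl)-3-methylbenzoic acid | Cc1ccc(-c2ccc(OC)cc2)c(C(=O)O)c1C(=O)c1ccc(OC)cc1
A6 | alternative 2 | lithiated trimethylsilyldiazomethane | [Li]C(=[N+]=[N-])[Si](C)(C)C
A7 | alternative 2 | 2-[(4-methoxyphenyl)ethynyl]-6-(4-methoxyphenyl)-3-methylbenzoic acid | Cc1ccc(-c2ccc(OC)cc2)c(C(=O)O)c1C#Cc1ccc(OC)cc1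
A8 | alternative 3 | rac-1,3-bis(4-methoxyphenyl)prop-2-yn-1-yl but-2-ynoate | CC#CC(=O)OC(c1ccc(OC)cc1)C#Cc1ccc(OC)cc1
A9 | alternative 3 | acetylene | C#C
A10 | alternative 3 | rac-3,4-bis(4-methoxyphenyl)-7-methylisobenzofuran-1(3H)-one | Cc1ccc(-c2ccc(OC)cc2)c2c1C(=O)OC2c1ccc(OC)cc1
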